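**Strategy.** The route opens ring C at C3–C4. The carbonyl carbon C4 sits directly on ring A, and C3 is an unsubstituted CH2. C2, which carries O1 and ring B, is the only stereocentre. Ring C can therefore be made by adding the C–H bond of a ring A aldehyde across an O1-bound 1-arylvinyl ether. One enantioselective rhodium hydroacylation forms C3–C4, closes ring C and places hydrogen on C2 (2S). Its precursor is a tetra-MOM 6-(1-arylvinyloxy)-3-prenylbenzaldehyde. It is built from a mirror-symmetric ring A phenol, which fixes the 6-prenyl pattern, and a ring B benzoic acid, by esterification, ester methylenation and bromine–lithium exchange/formylation.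

Key step: step 13

No precedent fixes the sense of induction for an enol ether in this hydroacylation. The enantiomer of DTBM-SEGPHOS that exposes the Re face of C2 is therefore chosen by a test reaction. Both enantiomers are equally available.

Abbreviations: prenyl = 3-methylbut-2-en-1-yl; MOM = methoxymethyl; TIPS = triisopropylsilyl; IPent = 1,3-bis[2,6-di(pentan-3-yl)phenyl]imidazol-2-ylidene. Flavanone numbering is used (O1, C2, C3, C4, C4a, C5–C8, C8a; ring B primed).

Design remarks:
- The formyl group enters last, at a carbon marked beforehand by bromine. Otherwise n-BuLi would have to choose between ring A, the C2'–H of ring B next to an OMOM group, the doubly activated prenyl CH2 groups and base-induced loss of aryloxide from the vinyl ether.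
- The ring B acid is coupled with a carbodiimide, so the MOM acetals never meet HCl.
- The rhodium cation is generated with a sodium tetraarylborate and not a silver salt, because the precursor holds an acid-labile enol ether next to an aldehyde.

**Step 1**
Reactants: 1 phloroglucinol
Product: 2 5-(triisopropylsilyloxy)benzene-1,3-diol
Conditions: TIPSCl (1 equiv), imidazole, DMF, 0 °C → rt; 1 used in threefold excess
Reagents that add atoms: triisopropylsilyl chloride, CC(C)[Si](Cl)(C(C)C)C(C)C
Why: Silyl ether formation on a threefold-symmetric triol is purely statistical, so an excess of cheap, water-soluble 1 should make the mono-TIPS ether the main silylated product and give ring A one orthogonal oxygen.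

**Step 2**
Reactants: 2 5-(triisopropylsilyloxy)benzene-1,3-diol
Product: 3 [3,5-bis(methoxymethoxy)phenoxy]triisopropylsilane
Conditions: MOMCl (2.5 equiv), iPr2NEt, CH2Cl2, 0 °C → rt
Reagents that add atoms: chloromethyl methyl ether, COCCl
Why: Amine-mediated O-alkylation (MOM acetal formation) of the two remaining equivalent phenols runs under conditions that leave an aryl TIPS ether untouched.

**Step 3**
Reactants: 3 [3,5-bis(methoxymethoxy)phenoxy]triisopropylsilane; 4 prenyl bromide
Product: 6 [3,5-bis(methoxymethoxy)-4-prenylphenoxy]triisopropylsilane, via aryllithium 5 (not isolated)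
Conditions: n-BuLi (1.1 equiv), THF, 0 °C, 1 h; then 4, −78 °C → rt
Reagents that add atoms: none
Why: In this directed ortho-metalation the C–H between the two OMOM groups is activated cooperatively while the bulky OTIPS group shields its own neighbours, and the aryllithium displaces the primary allylic bromide in an SN2 sense to put a linear prenyl group on the mirror plane.

**Step 4**
Reactants: 6 [3,5-bis(methoxymethoxy)-4-prenylphenoxy]triisopropylsilane
Product: 7 3,5-bis(methoxymethoxy)-4-prenylphenol
Conditions: TBAF, THF, 0 °C; water work-up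
Reagents that add atoms: none
Why: Fluoride-induced desilylation attacks only the Si–O bond and leaves MOM acetals and the alkene alone, unveiling the mirror-symmetric phenol.

**Step 5**
Reactants: 7 3,5-bis(methoxymethoxy)-4-prenylphenol
Product: 8 2-bromo-3,5-bis(methoxymethoxy)-4-prenylphenol
Conditions: NBS (1.0 equiv), CH2Cl2, −78 → −30 °C, dark
Reagents that add atoms: N-bromosuccinimide, O=C1CCC(=O)N1Br
Why: In this electrophilic aromatic bromination the two free ring positions are equivalent by symmetry and activated by three oxygen donors, so one equivalent of NBS at low temperature should brominate the ring far faster than the trisubstituted alkene and give a single regioisomer that marks the future C4a.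

**Step 6**
Reactants: 9 5-bromovanillin
Product: 10 3-bromo-4,5-dihydroxybenzaldehyde
Conditions: AlCl3, pyridine, CH2Cl2, reflux; then dilute aq HCl
Reagents that add atoms: none
Why: In this chelation-assisted aryl methyl ether cleavage aluminium binds the phenolate and the neighbouring methoxy oxygen and pyridine takes the activated methyl group, a standard conversion of vanillin-type aldehydes into catechols.

**Step 7**
Reactants: 10 3-bromo-4,5-dihydroxybenzaldehyde
Product: 11 3-bromo-4,5-bis(methoxymethoxy)benzaldehyde
Conditions: MOMCl (2.5 equiv), iPr2NEt, CH2Cl2, 0 °C → rt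
Reagents that add atoms: chloromethyl methyl ether, COCCl
Why: MOM acetal formation by O-alkylation of both catechol oxygens is routine, and the aldehyde and aryl bromide are inert to it.

**Step 8**
Reactants: 11 3-bromo-4,5-bis(methoxymethoxy)benzaldehyde
Product: 12 3-bromo-4,5-bis(methoxymethoxy)benzoic acid
Conditions: NaClO2, NaH2PO4, 2-methyl-2-butene, t-BuOH/H2O, rt
Reagents that add atoms: sodium chlorite NaClO2, [Na+].[O-]Cl=O
Why: The Pinnick oxidation works at a buffered pH that MOM acetals tolerate, and it is placed before prenylation so that no substrate alkene meets the hypochlorous acid formed.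

**Step 9**
Reactants: 12 3-bromo-4,5-bis(methoxymethoxy)benzoic acid; 13 prenylboronic acid pinacol ester
Product: 14 3,4-bis(methoxymethoxy)-5-prenylbenzoic acid
Conditions: PdCl2(IPent)(3-chloropyridine) (2 mol %), aq KOH (5 M), THF, 65 °C; then citric acid to pH 4–5, 0 °C
Reagents that add atoms: none
Why: In this Suzuki–Miyaura allyl–aryl coupling the very bulky carbene ligand should make the prenyl palladium intermediate eliminate reductively at its unsubstituted terminus to give the linear prenyl arene, and the carboxylate formed in aqueous KOH is a spectator.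

**Step 10**
Reactants: 8 2-bromo-3,5-bis(methoxymethoxy)-4-prenylphenol; 14 3,4-bis(methoxymethoxy)-5-prenylbenzoic acid
Product: 16 2-bromo-3,5-bis(methoxymethoxy)-4-prenylphenyl 3,4-bis(methoxymethoxy)-5-prenylbenzoate, via O-acylisourea 15 (not isolated)
Conditions: DCC, DMAP (cat.), CH2Cl2, 0 °C → rt
Reagents that add atoms: none
Why: The Steglich esterification activates the acid under neutral conditions, avoiding the HCl of an acid chloride preparation that would strip MOM groups, and DMAP passes the acyl group to the fairly acidic ortho-bromophenol.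

**Step 11**
Reactants: 16 2-bromo-3,5-bis(methoxymethoxy)-4-prenylphenyl 3,4-bis(methoxymethoxy)-5-prenylbenzoate
Product: 17 2-bromo-1-{1-[3,4-bis(methoxymethoxy)-5-prenylphenyl]vinyloxy}-3,5-bis(methoxymethoxy)-4-prenylbenzene
Conditions: Cp2Ti(CH2)(Cl)AlMe2 (1.3 equiv, toluene), pyridine (cat.), THF, −40 °C → rt; aq NaOH quench; basic Al2O3
Reagents that add atoms: Cp2Ti(CH2)(Cl)AlMe2 (Tebbe reagent), C[Al-]1(C)C[Ti](C2C=CC=C2)(C2C=CC=C2)[Cl+]1
Why: In the Tebbe methylenation the released titanium methylidene adds [2+2] to the ester carbonyl and cycloreverts to the enol ether, a conversion well established for aryl benzoates that ignores aryl bromides, acetals and trisubstituted alkenes.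

**Step 12**
Reactants: 17 2-bromo-1-{1-[3,4-bis(methoxymethoxy)-5-prenylphenyl]vinyloxy}-3,5-bis(methoxymethoxy)-4-prenylbenzene
Product: 19 2,4-bis(methoxymethoxy)-3-prenyl-6-{1-[3,4-bis(methoxymethoxy)-5-prenylphenyl]vinyloxy}benzaldehyde, via aryllithium 18 (not isolated)
Conditions: n-BuLi (1.05 equiv), THF, −78 °C, 10 min; DMF, −78 → 0 °C; pH 7 buffer
Reagents that add atoms: N,N-dimethylformamide, CN(C)C=O
Why: Bromine–lithium exchange followed by formylation with DMF is much faster at −78 °C than any deprotonation of ring B, of the prenyl CH2 groups or of the vinyl ether, so the formyl group enters only at the carbon that carried bromine.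

**Step 13**
Reactants: 19 2,4-bis(methoxymethoxy)-3-prenyl-6-{1-[3,4-bis(methoxymethoxy)-5-prenylphenyl]vinyloxy}benzaldehyde
Product: 20 (2S)-5,7,3',4'-tetrakis(methoxymethoxy)-6,5'-diprenylflavanone
Conditions: [Rh(cod)Cl]2 (2.5 mol %), DTBM-SEGPHOS (5.5 mol %) of the handedness that gives (2S)-20, NaB[3,5-(CF3)2C6H3]4 (5 mol %), THF, 60 °C, Ar, base-washed glassware
Reagents that add atoms: none
Why: Proposed new method: the cationic bisphosphine complex of monovalent rhodium should insert into the formyl C–H of 19 to give an acyl hydride of trivalent rhodium, the tethered C2=C3 enol ether then binds and inserts into Rh–H with hydride going to the fully substituted, cation-stabilising C2 and rhodium to the unhindered C3, and C3–C4 reductive elimination from the seven-membered rhodacycle releases 20. The closest known reaction type is the enantioselective rhodium-catalysed intramolecular hydroacylation of ortho-allylbenzaldehydes carrying 1,1-disubstituted alkenes, which gives six-membered benzo-fused ketones with the same metal and ligand family, whereas an oxygen atom in place of the benzylic CH2 of the tether is untested. Ring C closes in a 6-endo-trig sense (C2 and C3 both end up in the ring), and the 5-exo alternative to a 2-aryl-2-methylbenzofuran-3-one would need a tertiary benzylic alkylrhodium that both the bulky ligand and the enol ether polarity disfavour. C2 is set solely by the axially chiral ligand pocket, which must present the Re face of C2 to Rh–H to give 2S. Chemoselectivity rests on the substrate: both prenyl alkenes are trisubstituted and cannot reach the acyl rhodium centre through a viable ring (the ring A prenyl is meta to the formyl group), the enol ether has no allylic hydrogens so chain walking is impossible, and the ortho OMOM and O1 oxygens are hemilabile donors that should occupy the vacant site needed for CO de-insertion. The sodium tetraarylborate abstracts chloride without bringing in silver ions or traces of HBF4 that could hydrolyse the enol ether or trigger its ionic addition to the aldehyde.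

**Step 14**
Reactants: 20 (2S)-5,7,3',4'-tetrakis(methoxymethoxy)-6,5'-diprenylflavanone
Product: 21 (2S)-5,7,3',4'-tetrahydroxy-6,5'-diprenylflavanone (CNP0117506.1)
Conditions: aq HCl (3 M)/MeOH (1:5), 25–40 °C, monitored; NaHCO3 work-up
Reagents that add atoms: none
Why: Acid-catalysed transacetalisation to methanol removes all four MOM groups under conditions routinely used on prenylated flavanones, C2 is not enolisable, and dilute acid at mild temperature should avoid both retro-oxa-Michael ring opening and addition of the phenols to the prenyl alkenes.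

**Compound list**
1 | phloroglucinol | Oc1cc(O)cc(O)c1 | starting material
2 | 5-(triisopropylsilyloxy)benzene-1,3-diol | CC(C)[Si](Oc1cc(O)cc(O)c1)(C(C)C)C(C)C | intermediate
3 | [3,5-bis(methoxymethoxy)phenoxy]triisopropylsilane | COCOc1cc(OCOC)cc(O[Si](C(C)C)(C(C)C)C(C)C)c1 | intermediate
4 | prenyl bromide (1-bromo-3-methylbut-2-ene) | CC(C)=CCBr | starting material
5 | [4-lithio-3,5-bis(methoxymethoxy)phenoxy]triisopropylsilane (aryllithium) | [Li]c1c(OCOC)cc(O[Si](C(C)C)(C(C)C)C(C)C)cc1OCOC | intermediate
6 | [3,5-bis(methoxymethoxy)-4-prenylphenoxy]triisopropylsilane | CC(C)=CCc1c(OCOC)cc(O[Si](C(C)C)(C(C)C)C(C)C)cc1OCOC | intermediate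
7 | 3,5-bis(methoxymethoxy)-4-prenylphenol | CC(C)=CCc1c(OCOC)cc(O)cc1OCOC | intermediate
8 | 2-bromo-3,5-bis(methoxymethoxy)-4-prenylphenol | CC(C)=CCc1c(OCOC)cc(O)c(Br)c1OCOC | intermediate
9 | 5-bromovanillin | COc1cc(C=O)cc(Br)c1O | starting material
10 | 3-bromo-4,5-dihydroxybenzaldehyde | O=Cc1cc(O)c(O)c(Br)c1 | intermediate
11 | 3-bromo-4,5-bis(methoxymethoxy)benzaldehyde | O=Cc1cc(OCOC)c(OCOC)c(Br)c1 | intermediate
12 | 3-bromo-4,5-bis(methoxymethoxy)benzoic acid | OC(=O)c1cc(OCOC)c(OCOC)c(Br)c1 | intermediate
13 | prenylboronic acid pinacol ester | CC(C)=CCB1OC(C)(C)C(C)(C)O1 | starting material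
14 | 3,4-bis(methoxymethoxy)-5-prenylbenzoic acid | OC(=O)c1cc(OCOC)c(OCOC)c(CC=C(C)C)c1 | intermediate
15 | O-acylisourea from 14 and DCC | O=C(OC(=NC1CCCCC1)NC1CCCCC1)c1cc(OCOC)c(OCOC)c(CC=C(C)C)c1 | intermediate
16 | 2-bromo-3,5-bis(methoxymethoxy)-4-prenylphenyl 3,4-bis(methoxymethoxy)-5-prenylbenzoate | CC(C)=CCc1c(OCOC)cc(OC(=O)c2cc(OCOC)c(OCOC)c(CC=C(C)C)c2)c(Br)c1OCOC | intermediate
17 | 2-bromo-1-{1-[3,4-bis(methoxymethoxy)-5-prenylphenyl]vinyloxy}-3,5-bis(methoxymethoxy)-4-prenylbenzene | CC(C)=CCc1c(OCOC)cc(OC(=C)c2cc(OCOC)c(OCOC)c(CC=C(C)C)c2)c(Br)c1OCOC | intermediate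
18 | 2-lithio analogue of 17 (aryllithium) | CC(C)=CCc1c(OCOC)cc(OC(=C)c2cc(OCOC)c(OCOC)c(CC=C(C)C)c2)c([Li])c1OCOC | intermediate
19 | 2,4-bis(methoxymethoxy)-3-prenyl-6-{1-[3,4-bis(methoxymethoxy)-5-prenylphenyl]vinyloxy}benzaldehyde | O=Cc1c(OC(=C)c2cc(CC=C(C)C)c(OCOC)c(OCOC)c2)cc(OCOC)c(CC=C(C)C)c1OCOC | intermediate
20 | (2S)-5,7,3',4'-tetrakis(methoxymethoxy)-6,5'-diprenylflavanone | CC(C)=CCc1cc([C@@H]2CC(=O)c3c(cc(OCOC)c(CC=C(C)C)c3OCOC)O2)cc(OCOC)c1OCOC | intermediate
21 | (2S)-5,7,3',4'-tetrahydroxy-6,5'-diprenylflavanone (CNP0117506.1) | CC(C)=CCc1cc([C@@H]2CC(=O)c3c(cc(O)c(CC=C(C)C)c3O)O2)cc(O)c1O | target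

**Total steps:** 14.
**Longest linear sequence:** 10 (steps 1–5 and 10–14, from phloroglucinol). The ring B branch (steps 6–9) joins at step 10.

**Steps most likely to fail**

1. Step 13 (new method).
   - What may go wrong: decarbonylation of the acyl rhodium hydride before the hindered enol ether inserts; β-aryloxy elimination from the alkylrhodium intermediate; ionic attack of the nucleophilic enol ether terminus on the aldehyde; hydrolysis of the enol ether; or poor facial selectivity.
   - Fallback: it uses known chemistry, sets out from 8, 11 and 13, and comes back at 20. Treating 8 with n-BuLi (2.2 equiv, THF, −78 °C; O–H deprotonation, then bromine–lithium exchange) gives lithium 2-lithio-3,5-bis(methoxymethoxy)-4-prenylphenoxide F1. Acylation of F1 with N-methoxy-N-methylacetamide gives 1-[6-hydroxy-2,4-bis(methoxymethoxy)-3-prenylphenyl]ethanone F2. In parallel, 11 is coupled with 13 under the palladium catalysis of step 9, with K2CO3 as base, to give 3,4-bis(methoxymethoxy)-5-prenylbenzaldehyde F3. Claisen–Schmidt condensation of the two (KOH, EtOH, rt) gives (E)-1-[6-hydroxy-2,4-bis(methoxymethoxy)-3-prenylphenyl]-3-[3,4-bis(methoxymethoxy)-5-prenylphenyl]prop-2-en-1-one F4. NaOAc in refluxing EtOH closes this by oxa-Michael addition of its only free phenol, so the 6-prenyl pattern is kept, to give racemic 5,7,3',4'-tetrakis(methoxymethoxy)-6,5'-diprenylflavanone F5. The last operation is a kinetic resolution by asymmetric transfer hydrogenation [RhCl(Cp*)(TsDPEN), HCO2H/Et3N, EtOAc]. With the ligand enantiomer that consumes the (2R)-ketone, this gives cis-(2R,4R)-5,7,3',4'-tetrakis(methoxymethoxy)-6,5'-diprenylflavan-4-ol F6 and leaves (2S)-20, which is separated by chromatography.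

2. Step 5.
   - What may go wrong: attack of electrophilic bromine on the prenyl alkene (with participation of a neighbouring MOM oxygen), or double bromination.
   - Fallback: it sets out from aryllithium 5, made from 3 as in step 3, and comes back at 8. The alkene is brought in only after both halogens are in place. Quenching 5 with I2 gives [4-iodo-3,5-bis(methoxymethoxy)phenoxy]triisopropylsilane F7. TBAF then gives 4-iodo-3,5-bis(methoxymethoxy)phenol F8. NBS, now with no alkene present, gives 2-bromo-4-iodo-3,5-bis(methoxymethoxy)phenol F9. A chemoselective Suzuki–Miyaura coupling with 13 at the more reactive carbon–iodine bond [PdCl2(IPent)(3-chloropyridine), K3PO4, THF/H2O, rt to 40 °C] delivers 8.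

3. Step 14.
   - What may go wrong: acid-catalysed addition of the liberated phenols to the prenyl alkenes (chroman formation), incomplete cleavage, or erosion of enantiopurity through ring opening.
   - Fallback: it sets out from 20 and comes back at 21. The protic solvolysis is replaced by a buffered silylative acetal cleavage. TMSOTf and 2,2'-bipyridyl (CH2Cl2/MeCN, 0 °C) convert the aryl MOM ethers into aryl silyl ethers, giving (2S)-5,7,3',4'-tetrakis(trimethylsilyloxy)-6,5'-diprenylflavanone F10. Water at neutral pH then hydrolyses this to 21.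

**Further compounds**
F1 | step 13 | lithium 2-lithio-3,5-bis(methoxymethoxy)-4-prenylphenoxide | [Li]Oc1cc(OCOC)c(CC=C(C)C)c(OCOC)c1[Li]
F2 | step 13 | 1-[6-hydroxy-2,4-bis(methoxymethoxy)-3-prenylphenyl]ethanone | CC(=O)c1c(O)cc(OCOC)c(CC=C(C)C)c1OCOC
F3 | step 13 | 3,4-bis(methoxymethoxy)-5-prenylbenzaldehyde | O=Cc1cc(OCOC)c(OCOC)c(CC=C(C)C)c1
F4 | step 13 | (E)-1-[6-hydroxy-2,4-bis(methoxymethoxy)-3-prenylphenyl]-3-[3,4-bis(methoxymethoxy)-5-prenylphenyl]prop-2-en-1-one | CC(C)=CCc1cc(/C=C/C(=O)c2c(O)cc(OCOC)c(CC=C(C)C)c2OCOC)cc(OCOC)c1OCOC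
F5 | step 13 | racemic 5,7,3',4'-tetrakis(methoxymethoxy)-6,5'-diprenylflavanone | CC(C)=CCc1cc(C2CC(=O)c3c(cc(OCOC)c(CC=C(C)C)c3OCOC)O2)cc(OCOC)c1OCOC
F6 | step 13 | cis-(2R,4R)-5,7,3',4'-tetrakis(methoxymethoxy)-6,5'-diprenylflavan-4-ol | CC(C)=CCc1cc([C@H]2C[C@@H](O)c3c(cc(OCOC)c(CC=C(C)C)c3OCOC)O2)cc(OCOC)c1OCOC
F7 | step 5 | [4-iodo-3,5-bis(methoxymethoxy)phenoxy]triisopropylsilane | COCOc1cc(O[Si](C(C)C)(C(C)C)C(C)C)cc(OCOC)c1I
F8 | step 5 | 4-iodo-3,5-bis(methoxymethoxy)phenol | COCOc1cc(O)cc(OCOC)c1I
F9 | step 5 | 2-bromo-4-iodo-3,5-bis(methoxymethoxy)phenol | COCOc1cc(O)c(Br)c(OCOC)c1I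
F10 | step 14 | (2S)-5,7,3',4'-tetrakis(trimethylsilyloxy)-6,5'-diprenylflavanone | CC(C)=CCc1cc([C@@H]2CC(=O)c3c(cc(O[Si](C)(C)C)c(CC=C(C)C)c3O[Si](C)(C)C)O2)cc(O[Si](C)(C)C)c1O[Si](C)(C)C
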